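## Structural features

The target is a 3-deoxy-proanthocyanidin-type dimer. An upper 7,3',4'-trihydroxyflavan, with no oxygen at C3 or C5, is joined through C4 to C8' of a lower (−)-epigallocatechin unit (unprimed locants: upper unit; primed: lower unit). Each unit is a chroman (rings A/C and A'/C') with a 2-aryl group: a catechol ring B above and a pyrogallol ring B' below. The stereodescriptors of the SMILES read 2S,4R in the upper unit and 2'R,3'R in the lower unit. The upper 2-aryl group and the C4 substituent are therefore 1,3-trans across the C3 methylene, and the two adjacent lower centres are cis, as in the natural epi series. Fragile features are the nine free phenols (catechol and pyrogallol autoxidise, fastest in base) and the benzylic aryl-ether bonds C2–O1 and C2'–O1' (ionisation in acid, hydrogenolysis, base epimerisation at C2'). The doubly benzylic C4–C8' bond can also re-ionise in strong acid. The real difficulty is threefold: the upper unit has no 3-oxygen to bias attack at C4, the bond must go to C8' and not C6', and the upper (S)-benzylic ether must be made and kept enantiopure. The key step uses the fact that C4 is a methine bonded to two electron-rich arene carbons, C4a of ring A and C8' of ring A', so C4 can come from one aldehyde carbon that is arylated twice.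

## Logic of the disconnections

**13 ⇒ 12.** The eight O–CH2Ph bonds are cut (O7, O3', O4' above; O5', O7' and the three pyrogallol oxygens below). All phenols must be masked during the acidic C–C bond formation, and benzyl is the one group that leaves all eight positions in a single neutral operation. The gain is a lipophilic, chromatographable, oxidation-stable penultimate compound. The demand is that hydrogenolysis stops before the ring bonds C2–O1 and C2'–O1' are cleaved and that 13 is handled without air.

**12 ⇒ 8 + 10 (through 11).** C4–C8' and C4–C4a are cut. C4 carries one hydrogen and two electron-rich arenes, so it is an aldehyde carbon that has undergone two Friedel–Crafts reactions. The gain is large: ring C and the C4 stereocentre vanish, the molecule splits into two halves of similar size, and 10 brings both lower stereocentres from the chiral pool. The demands are: ring closure must precede intermolecular capture, closure must occur para to the benzyloxy group of ring A, capture must occur at C8' and trans to the 2-aryl group, and the C2–O1 bond must not ionise.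

**10 ⇒ 9.** The five phenolic O–benzyl bonds are cut. A free lower unit would offer C6' as well as C8', would need a donor solvent that weakens the Lewis acid, and would expose the pyrogallol ring to oxidation. Benzyl ethers at O5' and O7' crowd C6', and they cost no extra deprotection step because 13 ⇒ 12 is already a hydrogenolysis. The demand is phenol-selective alkylation that leaves 3'-OH free and avoids C-benzylation, oxidation and epimerisation at C2'.

**8 ⇒ 6 (through 7).** The carbonyl of 8 is traced back to the terminal alkene of 6, one carbon longer. 8 is a β-aryloxy aldehyde that can lose aryloxide by E1cB, so it should be made last, near neutrality, from a precursor without acidic C–H bonds. An ester at this position would place acidic hydrogens next to the ether during the basic etherification and would need a partial hydride reduction; both are avoided. The gain is a robust latent aldehyde. The demand is an alkene cleavage that spares three benzyl ethers and two electron-rich arenes.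

**6 ⇒ 3 + 5.** The aryl C–O bond is cut, not the benzylic one. Forming the ether at the arene carbon leaves the C–O bond of the stereocentre intact, so configuration is retained. Substitution at the 4-alkoxybenzylic carbon would risk ionisation and racemisation. The gain is two simple pieces. The demand is a copper-catalysed coupling of a hindered secondary alkoxide, which 3 tolerates because it has no acidic C–H and an inert alkene.

**5 ⇒ 4.** The O–benzyl bond is cut. The ring-A oxygen needs the same protecting group as the rest, and it must stay a donor so that ring A cyclises and later stabilises the C4 cation. The forward step is a routine phenol alkylation.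

**3 ⇒ 1 (through 2).** The bond between the carbinol carbon and the allyl CH2 is cut. Reagent-controlled allyl transfer to the aldehyde of 1 sets the only stereocentre that is not taken from the chiral pool, in one step from a purchasable compound. The demand is high selectivity for the Si face.

## Other disconnections considered

**Alternative 1:** The cut is at O1–C2 and C3–C4 of upper ring C, so C4 would carry both arenes before the heterocycle exists.
- Forward step: the ortho-hydroxy diarylmethanol A1 would be dehydrated by the bulky binaphthyl phosphoric acid A3 to an ortho-quinone methide. This would add ethyl vinyl ether A2 in an inverse-demand hetero-Diels–Alder reaction to give the 2-ethoxychroman A4.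
- In favour: the C4–C8' bond would be made from a C8'-metallated, fully benzylated lower unit and a salicylaldehyde. C8' versus C6' would then be settled by a selective halogenation and not by relative arene nucleophilicity. On this point the alternative is better than the chosen plan.
- In favour: C4 could be set under catalyst control, which is at least the equal of the 1,3-substrate control relied on here.
- Against: A4 has no ring B, and C2 is an acetal carbon. The 3,4-dioxygenated aryl group would have to be added later through the oxocarbenium ion, so the 2,4-trans relation would depend on a second facial selection at an ionisation-prone centre.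
- Against: the quinone methide carries a 2,4,6-trioxygenated aryl group at its terminus, which stabilises and shields it. Cycloaddition may be slow, and the acid may instead cleave the aryl–carbinol bond. A chiral catalyst on a chiral substrate also raises a matched/mismatched question.
- Comparison: both plans treat C4 as a diaryl methine. The chosen plan forms both aryl bonds at one carbon in one operation and sets C4 relative to an existing C2; the alternative sets C4 first and C2 afterwards. The alternative needs full benzylation, halogenation, metalation and addition, phenol unmasking, cycloaddition, C2 arylation and deprotection, which is clearly more than seven steps.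

**Alternative 2:** The cut is at C3'–C4' and O1'–C2' of lower ring C'.
- Forward step: the salicylaldehyde A5, which already bears the upper flavan next to its phenol, would be condensed with the α-benzyloxy ketone A6 under anhydrous mineral acid. Aldol condensation and cyclodehydration would give the flavylium salt A7, and cis-selective reduction of the pyrylium ring would finish the lower unit.
- In favour: the arene that first receives the upper unit could be a symmetrical phloroglucinol derivative, so no C8'/C6' question arises at the C4–aryl bond. This is better than the chosen plan on that one point.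
- In favour: the condensation is convergent and classical, and syn delivery of hydrogen gives the 2',3'-cis relation by default. On relative configuration of the lower unit it is the equal of the chiral-pool approach.
- Against: C2' and C3' would be created by reducing a flat cation far from any stereocentre. A nearly unbiased mixture of the 2'R,3'R and 2'S,3'S diastereomers must be expected, and the chiral pool is wasted.
- Against: the reduction must add hydrogen at C2', C3' and C4' without cleaving benzylic C–O bonds. The mineral acid also threatens the C4–aryl bond next to a trioxygenated ring.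
- Comparison: the C4–aryl bond still has to be made by trans-selective cation capture, so the stereochemical problem of the chosen key step is moved, not removed. Desymmetrising formylation, ketone synthesis, condensation, reduction and diastereomer separation make the route longer.

**Alternative 3:** The cut is at C8'–C8a' and C6'–C7', so ring A' is assembled around C8'.
- Forward step: heating the cyclobutenone A8 with the flavan-4-yl siloxyalkyne A9 would open A8 to a vinylketene. (2+2) addition to the alkyne, four-electron ring opening, six-electron ring closure and tautomerisation would give the phenol A10.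
- In favour: the mechanism places the flavanyl group between the free hydroxyl and the silyloxy group, so regiocontrol is complete. This is better than the chosen plan.
- In favour: the three oxygens of ring A' emerge differentiated (free OH for O1', silyl ether, benzyl ether). The conditions are neutral, so acid-labile bonds are safe; on functional-group safety it is equal or better.
- In favour: C4 would be set earlier by capture of the C4 cation with a slim alkynyl nucleophile. Axial attack should be at least as selective as with a bulky arene, so this is equal.
- Against: A10 holds only ring A' of the lower unit. Ring C', its two adjacent stereocentres in the harder 2,3-cis arrangement and the pyrogallol ring must all be built afterwards, and the chiral-pool lower unit is discarded.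
- Against: A9 is a sensitive ynol silyl ether that needs its own synthesis, A8 is a strained speciality reagent, and prolonged heating of a propargylic, benzylic C4–H centre risks isomerisation.
- Comparison: the alternative answers the regiochemical question most rigorously but at roughly twice the step count. The chosen plan accepts a selectivity that rests on sterics in return for using 9 intact.

Key step: step 6

Remark: the allylborane of step 1 is taken as a purchased solution, its isopinocampheyl groups being those derived from (+)-α-pinene, and (−)-epigallocatechin is taken as the natural 2R,3R enantiomer.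

## Route

Step 1
Reactants: 1 3,4-bis(benzyloxy)benzaldehyde
Product: 3 (S)-1-[3,4-bis(benzyloxy)phenyl]but-3-en-1-ol, via homoallylic diisopinocampheylborinate 2 (not isolated)
Conditions: (−)-Ipc2B(allyl) (1 M in pentane, 1.3 equiv), Et2O/THF, −78 °C; then 3 M NaOH, 30% H2O2, 0 °C → rt
Reagents that add atoms: (−)-B-allyldiisopinocampheylborane, C=CCB([C@@H]1C[C@@H]2C[C@H]([C@H]1C)C2(C)C)[C@@H]1C[C@@H]2C[C@H]([C@H]1C)C2(C)C
Why: Brown allylation; allyl is transferred through a closed six-membered chair transition state in which the isopinocampheyl groups derived from (+)-α-pinene direct attack to the Si face of the aryl aldehyde, which gives the S carbinol, and alkaline peroxide then cleaves the B–O and B–C bonds of 2.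

Step 2
Reactants: 4 3-iodophenol
Product: 5 1-(benzyloxy)-3-iodobenzene
Conditions: BnBr (1.1 equiv), K2CO3 (1.5 equiv), DMF, rt
Reagents that add atoms: benzyl bromide, BrCc1ccccc1
Why: Williamson ether synthesis; the phenoxide displaces bromide from the benzylic carbon (SN2) and the aryl iodide is inert under these conditions.

Step 3
Reactants: 3 (S)-1-[3,4-bis(benzyloxy)phenyl]but-3-en-1-ol; 5 1-(benzyloxy)-3-iodobenzene (1.5 equiv)
Product: 6 4-{(1S)-1-[3-(benzyloxy)phenoxy]but-3-en-1-yl}-1,2-bis(benzyloxy)benzene
Conditions: CuI (10 mol%), 3,4,7,8-tetramethyl-1,10-phenanthroline (20 mol%), Cs2CO3 (2 equiv), toluene, 4 Å MS, 110 °C, Ar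
Reagents that add atoms: none
Why: Ullmann-type copper-catalysed C–O coupling of an aryl iodide with a secondary alkoxide; the carbinol C–O bond is not broken, so the S configuration is retained, and 3 has no acidic C–H and only an isolated alkene, so carbonate at 110 °C offers no elimination or retro-aldol pathway.

Step 4
Reactants: 6 4-{(1S)-1-[3-(benzyloxy)phenoxy]but-3-en-1-yl}-1,2-bis(benzyloxy)benzene
Product: 8 (S)-3-[3-(benzyloxy)phenoxy]-3-[3,4-bis(benzyloxy)phenyl]propanal, via vicinal diol 7 (not isolated)
Conditions: OsO4 (2 mol%), NaIO4 (4 equiv), 2,6-lutidine (2 equiv), 1,4-dioxane/H2O (3:1), rt; used at once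
Reagents that add atoms: osmium tetroxide, O=[Os](=O)(=O)=O (delivers the oxygen atoms); sodium periodate, [Na+].[O-]I(=O)(=O)=O (re-oxidant that replaces them)
Why: Lemieux–Johnson oxidation; catalytic dihydroxylation of the terminal alkene gives diol 7, which periodate cleaves in the same pot, while 2,6-lutidine buffers the medium so that the β-aryloxy aldehyde is neither over-oxidised nor pushed into E1cB loss of aryloxide; benzyl ethers, arenes and the stereocentre are not involved.

Step 5
Reactants: 9 (−)-epigallocatechin
Product: 10 5,7,3',4',5'-penta-O-benzyl-(−)-epigallocatechin, i.e. (2R,3R)-5,7-bis(benzyloxy)-2-[3,4,5-tris(benzyloxy)phenyl]chroman-3-ol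
Conditions: BnBr (5.5 equiv), K2CO3 (6 equiv), degassed DMF, −10 °C → rt, Ar, dark
Reagents that add atoms: benzyl bromide, BrCc1ccccc1
Why: Williamson benzylation; carbonate deprotonates only the five phenols and not the secondary C3 alcohol, so 3-OH stays free, while exclusion of oxygen and the low temperature limit pyrogallol autoxidation, C-benzylation of ring A and epimerisation at C2.

Step 6
Reactants: 8 (S)-3-[3-(benzyloxy)phenoxy]-3-[3,4-bis(benzyloxy)phenyl]propanal; 10 5,7,3',4',5'-penta-O-benzyl-(−)-epigallocatechin (2 equiv)
Product: 12 (2R,3R)-5,7-bis(benzyloxy)-8-{(2S,4R)-7-(benzyloxy)-2-[3,4-bis(benzyloxy)phenyl]chroman-4-yl}-2-[3,4,5-tris(benzyloxy)phenyl]chroman-3-ol, via flavan-4-ol 11 (not isolated)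
Conditions: BF3·OEt2 (1.5 equiv), CH2Cl2 (0.02 M), −78 → −40 °C until 8 is consumed; then 10 in CH2Cl2, −78 → −20 °C; sat. NaHCO3
Reagents that add atoms: none
Why: BF3 coordinates the aldehyde oxygen of 8, and the ring-A carbon ortho to the ether oxygen and para to the benzyloxy group attacks the carbonyl in a 6-exo-trig Friedel–Crafts hydroxyalkylation, which forms C4–C4a, closes ring C and gives flavan-4-ol 11 as its boron-bound epimers. The same Lewis acid then ionises the C4–O bond of 11, because the benzylic cation is para to the 7-benzyloxy group, and the cation is captured at C8' of 10 in an intermolecular Friedel–Crafts alkylation that forms C4–C8'. The closest known reaction type is the double Friedel–Crafts condensation of one aldehyde with two arenes, here intramolecular first and intermolecular second, combined with the Lewis-acid coupling of C4-oxygenated flavans with benzylated flavan-3-ols. The only new stereocentre is C4, and the existing C2 centre controls it: the cation adopts a half-chair with the 2-aryl group pseudo-equatorial, and pseudo-axial attack anti to the axial C3–H bond places the incoming arene trans to the 2-aryl group, which is the 4R configuration. The carbinol configuration of 11 does not matter because ionisation erases it. Site selectivity on ring A should follow from the para-directing benzyloxy group and from crowding at the carbon between the two oxygens. Selectivity for C8' over C6' should follow from the two benzyloxy groups that flank C6' in 10, and adding 10 only after 8 is consumed prevents intermolecular attack on the aldehyde. Low temperature and dilution are relied on to hold back elimination to the flav-3-ene, self-alkylation of ring A and ionisation of the C2–O1 bond.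

Step 7
Reactants: 12 (2R,3R)-5,7-bis(benzyloxy)-8-{(2S,4R)-7-(benzyloxy)-2-[3,4-bis(benzyloxy)phenyl]chroman-4-yl}-2-[3,4,5-tris(benzyloxy)phenyl]chroman-3-ol
Product: 13 (2R,3R)-8-[(2S,4R)-2-(3,4-dihydroxyphenyl)-7-hydroxychroman-4-yl]-2-(3,4,5-trihydroxyphenyl)chroman-3,5,7-triol (CNP0211965.1)
Conditions: H2 (1 atm), Pd(OH)2/C, THF/MeOH (1:1), rt; filtration under Ar, Sephadex LH-20, lyophilisation
Reagents that add atoms: none
Why: Heterogeneous hydrogenolysis of the eight benzyl–oxygen bonds; the C–C bonds at C4 are not cleaved, and the cyclic benzylic bonds C2–O1 and C2'–O1' react far more slowly than O-benzyl groups under neutral conditions at 1 atm, so the reaction is stopped when hydrogen uptake ceases; no stereocentre is touched.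

## Compound list

1 | 3,4-bis(benzyloxy)benzaldehyde | O=Cc1ccc(OCc2ccccc2)c(OCc2ccccc2)c1 | starting material
2 | (S)-1-[3,4-bis(benzyloxy)phenyl]but-3-en-1-yl diisopinocampheylborinate (formed in the flask, not isolated) | C=CC[C@H](OB([C@@H]1C[C@@H]2C[C@H]([C@H]1C)C2(C)C)[C@@H]1C[C@@H]2C[C@H]([C@H]1C)C2(C)C)c1ccc(OCc2ccccc2)c(OCc2ccccc2)c1 | intermediate
3 | (S)-1-[3,4-bis(benzyloxy)phenyl]but-3-en-1-ol | C=CC[C@H](O)c1ccc(OCc2ccccc2)c(OCc2ccccc2)c1 | intermediate
4 | 3-iodophenol | Oc1cccc(I)c1 | starting material
5 | 1-(benzyloxy)-3-iodobenzene | Ic1cccc(OCc2ccccc2)c1 | intermediate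
6 | 4-{(1S)-1-[3-(benzyloxy)phenoxy]but-3-en-1-yl}-1,2-bis(benzyloxy)benzene | C=CC[C@H](Oc1cccc(OCc2ccccc2)c1)c1ccc(OCc2ccccc2)c(OCc2ccccc2)c1 | intermediate
7 | (4S)-4-[3-(benzyloxy)phenoxy]-4-[3,4-bis(benzyloxy)phenyl]butane-1,2-diol, both C2 epimers (formed in the flask, not isolated) | OCC(O)C[C@H](Oc1cccc(OCc2ccccc2)c1)c1ccc(OCc2ccccc2)c(OCc2ccccc2)c1 | intermediate
8 | (S)-3-[3-(benzyloxy)phenoxy]-3-[3,4-bis(benzyloxy)phenyl]propanal | O=CC[C@H](Oc1cccc(OCc2ccccc2)c1)c1ccc(OCc2ccccc2)c(OCc2ccccc2)c1 | intermediate
9 | (−)-epigallocatechin, (2R,3R) | Oc1cc(O)c2c(c1)O[C@H](c1cc(O)c(O)c(O)c1)[C@H](O)C2 | starting material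
10 | (2R,3R)-5,7-bis(benzyloxy)-2-[3,4,5-tris(benzyloxy)phenyl]chroman-3-ol | C(c1ccccc1)Oc1cc(OCc3ccccc3)c2c(c1)O[C@H](c1cc(OCc3ccccc3)c(OCc3ccccc3)c(OCc3ccccc3)c1)[C@H](O)C2 | intermediate
11 | (2S)-7-(benzyloxy)-2-[3,4-bis(benzyloxy)phenyl]chroman-4-ol, both C4 epimers (formed in the flask, not isolated) | c1ccccc1COc1ccc2c(c1)O[C@H](c1ccc(OCc3ccccc3)c(OCc3ccccc3)c1)CC2O | intermediate
12 | (2R,3R)-5,7-bis(benzyloxy)-8-{(2S,4R)-7-(benzyloxy)-2-[3,4-bis(benzyloxy)phenyl]chroman-4-yl}-2-[3,4,5-tris(benzyloxy)phenyl]chroman-3-ol | c1ccccc1COc1ccc2c(c1)O[C@H](c1ccc(OCc3ccccc3)c(OCc3ccccc3)c1)C[C@H]2c1c(OCc3ccccc3)cc(OCc3ccccc3)c2c1O[C@H](c1cc(OCc3ccccc3)c(OCc3ccccc3)c(OCc3ccccc3)c1)[C@H](O)C2 | intermediate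
13 | (2R,3R)-8-[(2S,4R)-2-(3,4-dihydroxyphenyl)-7-hydroxychroman-4-yl]-2-(3,4,5-trihydroxyphenyl)chroman-3,5,7-triol | Oc1ccc2c(c1)O[C@H](c1ccc(O)c(O)c1)C[C@H]2c1c(O)cc(O)c2c1O[C@H](c1cc(O)c(O)c(O)c1)[C@H](O)C2 | target

## Step count and least certain steps

Total: 7 steps. Longest linear sequence: 5 steps (1 → 3 → 6 → 8 → 12 → 13; the branch from 4 is equally long, the branch from 9 has 3 steps).

**Step 6 (key step).** The most likely failure is premature ionisation of 11 before 10 is present. The C4 cation would then alkylate ring A of a second molecule or eliminate to the flav-3-ene and oligomerise. Further losses may come from incomplete facial selectivity at C4 and from loss of aryloxide from 8 under the Lewis acid. The fallback separates ring closure from coupling and stores the electrophile in a stable form. It sets out from 8. Trimethyl orthoformate and pyridinium p-toluenesulfonate in MeOH would give the dimethyl acetal F1. Cyclisation with BF3·OEt2 in CH2Cl2 at −78 °C (acetal Friedel–Crafts reaction, the cation being re-trapped by methanol) would give the isolable 4-methoxyflavan F2. This would then be coupled with 10 under catalytic TMSOTf in CH2Cl2 at −78 → −40 °C, the established activation of 4-alkoxyflavans. The fallback returns to the route at 12.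

**Step 3.** The most likely failure is slow coupling of the hindered secondary benzylic alkoxide. Hydrodeiodination of 5 and copper-mediated oxidation of the alkoxide to the ketone would then compete, and the latter could erode enantiopurity if reversible. The fallback replaces catalysis by a hypervalent-iodine arylating agent. It sets out from 3 and 5. In one pot (mCPBA, TsOH·H2O, then 1,3,5-trimethoxybenzene, MeCN), 5 would be converted into the aryl(trimethoxyphenyl)iodonium tosylate F3. The sodium alkoxide of 3 (t-BuONa, toluene, rt) would be arylated by F3 with transfer of the 3-benzyloxyphenyl group and retention at carbon. The fallback returns at 6.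

**Step 4.** The most likely failure is β-elimination of 3-benzyloxyphenoxide from 8 (retro-oxa-Michael, E1cB) during the aqueous oxidation, work-up or chromatography. The fallback avoids accumulating the aldehyde in water. It sets out from 6. Ozonolysis in CH2Cl2/MeOH at −78 °C to the end point of an indicator dye, followed by NaBH4 in the same flask, would give the stable primary alcohol F4. After purification, F4 would be oxidised with Dess–Martin periodinane and NaHCO3 in CH2Cl2 at 0 °C immediately before step 6. The fallback returns at 8.

**Step 5.** The most likely failure is autoxidation of the pyrogallol ring in the basic medium, together with C-benzylation of ring A and partial epimerisation at C2, so that little pure 10 is obtained. The fallback omits the protection. It sets out from 8 and 9. After cyclisation of 8 as in step 6, free 9 (excess, dissolved in THF) would be added as the nucleophile to give the tri-O-benzyl ether F5. Lower C8'/C6' selectivity and reversed-phase purification would be accepted. Hydrogenolysis of F5 under the conditions of step 7 returns to the route at 13.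

**Step 7.** The most likely failure is over-reduction, that is hydrogenolytic opening of the benzylic C2–O1 bond of the 3-deoxy unit. Stalling at partly debenzylated stages and air oxidation of 13 during isolation are also possible. The fallback replaces hydrogenolysis by Lewis-acid dealkylation. It sets out from 12. BCl3 with pentamethylbenzene as a non-basic benzyl-cation scavenger in CH2Cl2 at −78 °C, followed by a methanol quench, would cleave the eight benzyl ethers. The fallback returns at 13 and passes through no new isolated compound.

## Further compounds

F1 | step 6 | 4-{(1S)-1-[3-(benzyloxy)phenoxy]-3,3-dimethoxypropyl}-1,2-bis(benzyloxy)benzene | COC(OC)C[C@H](Oc1cccc(OCc2ccccc2)c1)c1ccc(OCc2ccccc2)c(OCc2ccccc2)c1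
F2 | step 6 | (2S)-7-(benzyloxy)-2-[3,4-bis(benzyloxy)phenyl]-4-methoxychroman, both C4 epimers | c1ccccc1COc1ccc2c(c1)O[C@H](c1ccc(OCc3ccccc3)c(OCc3ccccc3)c1)CC2OC
F3 | step 3 | [3-(benzyloxy)phenyl](2,4,6-trimethoxyphenyl)iodonium 4-methylbenzenesulfonate | COc1cc(OC)c([I+]c2cccc(OCc3ccccc3)c2)c(OC)c1.Cc1ccc(cc1)S(=O)(=O)[O-]
F4 | step 4 | (S)-3-[3-(benzyloxy)phenoxy]-3-[3,4-bis(benzyloxy)phenyl]propan-1-ol | OCC[C@H](Oc1cccc(OCc2ccccc2)c1)c1ccc(OCc2ccccc2)c(OCc2ccccc2)c1
F5 | step 5 | (2R,3R)-8-{(2S,4R)-7-(benzyloxy)-2-[3,4-bis(benzyloxy)phenyl]chroman-4-yl}-2-(3,4,5-trihydroxyphenyl)chroman-3,5,7-triol | c1ccccc1COc1ccc2c(c1)O[C@H](c1ccc(OCc3ccccc3)c(OCc3ccccc3)c1)C[C@H]2c1c(O)cc(O)c2c1O[C@H](c1cc(O)c(O)c(O)c1)[C@H](O)C2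
F0 | step 7 | none | none
A1 | alternative 1 | [4-(benzyloxy)-2-hydroxyphenyl](3,5,7,3',4',5'-hexa-O-benzylepigallocatechin-8-yl)methanol, carbinol centre unassigned | OC(c1ccc(OCc2ccccc2)cc1O)c1c(OCc2ccccc2)cc(OCc2ccccc2)c2c1O[C@H](c1cc(OCc3ccccc3)c(OCc3ccccc3)c(OCc3ccccc3)c1)[C@H](OCc1ccccc1)C2
A2 | alternative 1 | ethyl vinyl ether | C=COCC
A3 | alternative 1 | 3,3'-bis(2,4,6-triisopropylphenyl)-1,1'-binaphthyl-2,2'-diyl hydrogen phosphate, axial configuration to be chosen | O=P1(O)Oc2c(-c3c(C(C)C)cc(C(C)C)cc3C(C)C)cc3ccccc3c2-c2c(O1)c(-c3c(C(C)C)cc(C(C)C)cc3C(C)C)cc3ccccc23
A4 | alternative 1 | (2R,3R)-3,5,7-tris(benzyloxy)-8-[(4R)-7-(benzyloxy)-2-ethoxychroman-4-yl]-2-[3,4,5-tris(benzyloxy)phenyl]chroman, acetal carbon unassigned | c1ccccc1COc1ccc2c(c1)OC(OCC)C[C@H]2c1c(OCc2ccccc2)cc(OCc2ccccc2)c2c1O[C@H](c1cc(OCc3ccccc3)c(OCc3ccccc3)c(OCc3ccccc3)c1)[C@H](OCc1ccccc1)C2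
A5 | alternative 2 | 4,6-bis(benzyloxy)-3-{(2S,4R)-7-(benzyloxy)-2-[3,4-bis(benzyloxy)phenyl]chroman-4-yl}-2-hydroxybenzaldehyde | c1ccccc1COc1ccc2c(c1)O[C@H](c1ccc(OCc3ccccc3)c(OCc3ccccc3)c1)C[C@H]2c1c(OCc2ccccc2)cc(OCc2ccccc2)c(C=O)c1O
A6 | alternative 2 | 2-(benzyloxy)-1-[3,4,5-tris(benzyloxy)phenyl]ethan-1-one | O=C(COCc1ccccc1)c1cc(OCc2ccccc2)c(OCc2ccccc2)c(OCc2ccccc2)c1
A7 | alternative 2 | 3,5,7-tris(benzyloxy)-8-{(2S,4R)-7-(benzyloxy)-2-[3,4-bis(benzyloxy)phenyl]chroman-4-yl}-2-[3,4,5-tris(benzyloxy)phenyl]chromenylium chloride | c1ccccc1COc1ccc2c(c1)O[C@H](c1ccc(OCc3ccccc3)c(OCc3ccccc3)c1)C[C@H]2c1c(OCc2ccccc2)cc(OCc2ccccc2)c2cc(OCc3ccccc3)c(-c3cc(OCc4ccccc4)c(OCc4ccccc4)c(OCc4ccccc4)c3)[o+]c12.[Cl-]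
A8 | alternative 3 | 3-(benzyloxy)cyclobut-2-en-1-one | O=C1CC(OCc2ccccc2)=C1
A9 | alternative 3 | ({(2S,4S)-7-(benzyloxy)-2-[3,4-bis(benzyloxy)phenyl]chroman-4-yl}ethynyloxy)triisopropylsilane, 2,4-trans | c1ccccc1COc1ccc2c(c1)O[C@H](c1ccc(OCc3ccccc3)c(OCc3ccccc3)c1)C[C@H]2C#CO[Si](C(C)C)(C(C)C)C(C)C
A10 | alternative 3 | 5-(benzyloxy)-2-{(2S,4R)-7-(benzyloxy)-2-[3,4-bis(benzyloxy)phenyl]chroman-4-yl}-3-[(triisopropylsilyl)oxy]phenol, 2,4-trans | c1ccccc1COc1ccc2c(c1)O[C@H](c1ccc(OCc3ccccc3)c(OCc3ccccc3)c1)C[C@H]2c1c(O)cc(OCc2ccccc2)cc1O[Si](C(C)C)(C(C)C)C(C)C
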